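The ten-membered ring is closed at C5–C6 by an anionic oxy-Cope ring expansion. The feature exploited is that this ring holds the C9 ketone, its α-carbon C10 and β-carbon C5 on one side of the new bond and C6–C7–C8 on the other, a cyclodec-5-enone retron. The precursor is a 1-vinylbicyclo[3.2.1]octan-2-ol (C8–C9 still bonded, ring A absent) whose carbinol C9 carries an acyclic alkenyl chain ending in CH2Cl. One operation cleaves C8–C9, forms C5–C6 and sets C5; the resulting enolate then closes ring A at C10–C1 and sets the quaternary C10. C7=C8 is later transposed into the C7 carbinol by a singlet-oxygen ene reaction.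

Key step: step 11

Remark on labels: atoms carry kaurane numbers. In the target SMILES read left to right they are C17H2=C16, C15(=O), C8, C14H=, C13H, C12H2, C11H(OAc), C9(=O), C10 (bearing C20H3), C1H2, C2H2, C3H2, C4 (bearing two methyl groups), C5H, C6H2, C7H(OH). Ring A is C1–C5 plus C10. The ten-membered ring is C5–C6–C7–C8–C14–C13–C12–C11–C9–C10. The cyclopentenone is C8, C14, C13, C16, C15. Compounds 28 to 35 are named as 8,9-secokauranes (no C8–C9 bond) with full CIP descriptors.

Remark on the chemistry: the target is read as (5R,7R,10R,11S,13R), and commercial (+)-nopinone is taken as (1R,5S); its C5 becomes C13 of the target.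

Step 1
Reactants: 1 (+)-nopinone, (1R,5S)-6,6-dimethylbicyclo[3.1.1]heptan-2-one; 2 acetaldehyde
Product: 6 (1R,5R)-3-[(E)-ethylidene]-6,6-dimethylbicyclo[3.1.1]heptan-2-one, via lithium enolate 3 (not isolated), via lithium aldolate 4 (not isolated), via aldol mesylate 5 (not isolated)
Conditions: LiN(i-Pr)2, THF, −78 °C; 2; MsCl, −78 → 0 °C; DBU, rt
Reagents that add atoms: none
Why: Nopinone can enolise only toward C3 because the other α-carbon is a bridgehead, so aldol addition, mesylation and E1cB elimination (aldol condensation) should give the (E)-enone and thereby fix which α-carbon becomes C8, the pinane stereocentres being untouched.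

Step 2
Reactants: 6
Product: 8 (2E,4R)-2-ethylidene-4-(prop-1-en-2-yl)cyclohexan-1-one, via dienyl acetate 7 (not isolated)
Conditions: BF3·OEt2, Zn(OAc)2, Ac2O, 0 °C → rt; aqueous work-up; then K2CO3 (cat.), MeOH, 0 °C
Reagents that add atoms: none
Why: Lewis-acid activation of the ketone should trigger heterolysis of the strained cyclobutane bond between the α-bridgehead and the gem-dimethyl carbon (acid-mediated cyclobutane fragmentation of nopinones to 4-isopropenylcyclohexenyl acetates), the tertiary cation losing a proton to the isopropenyl group and methanolysis returning the ketone, with the C13 stereocentre (4R) carried over unchanged from 1.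

Step 3
Reactants: 8
Product: 9 (2E,4R)-4-(3-chloroprop-1-en-2-yl)-2-ethylidenecyclohexan-1-one
Conditions: Ca(OCl)2, CO2 (solid), CH2Cl2–H2O, 0 °C
Reagents that add atoms: calcium hypochlorite Ca(OCl)2, [Ca+2].[O-]Cl.[O-]Cl
Why: HOCl formed in the flask should chlorinate the electron-rich isopropenyl group by an ene-type allylic chlorination with double-bond shift (as known for isopropenyl terpenes such as carvone), while the electron-poor enone double bond is inert.

Step 4
Reactants: 9
Product: 11 (1S,5R)-1-ethenyl-6-methylidenebicyclo[3.2.1]octan-2-one, via potassium dienolate 10 (not isolated)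
Conditions: KOt-Bu, t-BuOH–THF, 0 °C → rt
Reagents that add atoms: none
Why: Under equilibrating conditions the extended dienolate from γ-deprotonation should be alkylated at its α-carbon by the tethered allylic chloride (deconjugative intramolecular α-alkylation, 5-exo-tet), creating the quaternary bridgehead C8 with its vinyl group; the tether from C13 can bridge only cis, so C13 dictates C8 (1S).

Step 5
Reactants: 12 2-methylpropanenitrile (isobutyronitrile); 13 1-bromo-3-chloropropane
Product: 15 5-chloro-2,2-dimethylpentanenitrile, via lithiated nitrile 14 (not isolated)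
Conditions: LiN(i-Pr)2, THF, −78 °C; 13, −78 °C → rt
Reagents that add atoms: none
Why: SN2 alkylation of the α-cyano carbanion should occur selectively at the bromide-bearing carbon, leaving the chloride that later closes ring A.

Step 6
Reactants: 15
Product: 17 5-chloro-2,2-dimethylpentanal, via aluminium aldimine 16 (not isolated)
Conditions: i-Bu2AlH, CH2Cl2, −78 °C; then aq. HCl, 0 °C
Reagents that add atoms: water, O
Why: Partial reduction of a hindered nitrile with i-Bu2AlH stops at the aluminium aldimine, and acidic hydrolysis should release the aldehyde.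

Step 7
Reactants: 17
Product: 18 1,1-dibromo-6-chloro-3,3-dimethylhex-1-ene
Conditions: CBr4, PPh3, CH2Cl2, 0 °C
Reagents that add atoms: carbon tetrabromide, BrC(Br)(Br)Br
Why: Ramirez dibromo-olefination (first stage of the Corey–Fuchs sequence) is reliable on non-enolisable α-quaternary aldehydes.

Step 8
Reactants: 18
Product: 20 7-chloro-4,4-dimethylhept-2-yne, via lithium acetylide 19 (not isolated)
Conditions: n-BuLi (2.1 equiv), THF, −78 °C; then MeI, DMPU, −78 °C → rt
Reagents that add atoms: iodomethane, CI
Why: Bromine–lithium exchange and Fritsch–Buttenberg–Wiechell rearrangement (second stage of the Corey–Fuchs reaction) should give the lithium acetylide, which is C-methylated by iodomethane faster than it can attack the primary chloride.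

Step 9
Reactants: 20
Product: 22 (E)-7-chloro-2-iodo-4,4-dimethylhept-2-ene, via alkenylzirconocene chloride 21 (not isolated)
Conditions: Cp2Zr(H)Cl, THF, rt → 40 °C; then I2, 0 °C
Reagents that add atoms: iodine, II
Why: Hydrozirconation is a syn addition that places zirconium on the alkyne carbon remote from the tert-alkyl group, and iodinolysis with retention should give the (E)-iodide in which the methyl group is cis to C4, the geometry on which the C10 configuration later depends.

Step 10
Reactants: 22; 11
Product: 25 (1S,2R,5R)-2-[(2E)-7-chloro-4,4-dimethylhept-2-en-2-yl]-1-ethenyl-6-methylidenebicyclo[3.2.1]octan-2-ol, via alkenyllithium 23 (not isolated), via alkenylcerium dichloride 24 (not isolated)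
Conditions: 22, t-BuLi (2.1 equiv), Et2O, −78 °C; CeCl3, THF, −78 °C; then 11, −78 → −40 °C; aq. NH4Cl
Reagents that add atoms: none
Why: Iodine–lithium exchange with retention and transmetalation to the weakly basic organocerium reagent should allow 1,2-addition to the enolisable ketone from the face of the one-carbon bridge C14, because the other face is screened by the axial C8–C15 bond of the two-carbon bridge; this places the alkenyl group axial (2R), gauche to the equatorial bridgehead vinyl group.

Step 11
Reactants: 25
Product: 28 (5R,7E,10R,13R)-8,9-secokaura-7,16-dien-9-one, via potassium alkoxide 26 (not isolated), via potassium enolate 27 (not isolated)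
Conditions: KH, 18-crown-6, THF, 0 °C → rt, then 50 °C
Reagents that add atoms: none
Why: Deprotonation gives alkoxide 26, whose 1,5-diene C6=C7–C8–C9(O−)–C10=C5 undergoes a [3,3]-sigmatropic shift that breaks C8–C9 and forms C5–C6, expanding the six-membered ring C8–C9–C11–C12–C13–C14 to the ten-membered ring and giving enolate 27, whose carbon C10 then displaces chloride at C1. The closest known reaction type is the anionic oxy-Cope ring expansion of 1-vinyl-2-alkenylbicycloalkan-2-olates to bridged medium-ring enolates with in situ enolate alkylation. The ten-membered ring closes by the concerted ring-expanding shift through a chair transition state (the equatorial vinyl and axial alkenyl groups are gauche, so a boat is not accessible), and ring A closes by 6-exo-tet SN2 alkylation. C5 is controlled by the bicycle: in the chair, C6 bonds to the face of C10=C5 that faces C8, with the bulky C4 group pseudo-equatorial, which relays the C8/C9 configuration (itself derived from C13) into 5R. C10 is controlled by the enolate: it is trans within the ten-membered ring, so C6 stands perpendicular on its inner face and the C4-to-C1 tether can reach C10 only from the outer face, and because the methyl group is cis to C4 this places the methyl trans to H5 (10R). The step needs the [3,3] shift to outrun alkoxide fragmentation and C-alkylation to outrun proton transfer or O-alkylation; the crown-ether-separated potassium alkoxide and the release of bicyclic strain should secure the first, and the trans relationship of C9 and C4 on the alkene (which excludes ether formation) together with the Thorpe–Ingold effect of the gem-dimethyl group the second.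

Step 12
Reactants: 28
Product: 30 (5R,7E,10R,11S,13S)-11-hydroxy-8,9-secokaura-7,16-dien-9-one, via potassium enolate 29 (not isolated)
Conditions: KN(SiMe3)2, THF, −78 °C; 2-(benzenesulfonyl)-3-phenyloxaziridine, −78 °C; aq. NH4Cl
Reagents that add atoms: 2-(benzenesulfonyl)-3-phenyloxaziridine (Davis oxaziridine), O=S(=O)(c1ccccc1)N1OC1c1ccccc1
Why: C11 is the only enolisable position because C10 is quaternary, and Davis hydroxylation of the enolate (formed with C12 cis to the oxygen to avoid allylic strain against C10) should occur on the outer face, away from the transannular C7=C8 unit, which corresponds to 11S.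

Step 13
Reactants: 30
Product: 31 (5R,7E,10R,11S,13S)-11-acetoxy-8,9-secokaura-7,16-dien-9-one
Conditions: Ac2O, pyridine, DMAP (cat.), CH2Cl2, 0 °C
Reagents that add atoms: acetic anhydride, CC(=O)OC(C)=O
Why: Acylation of the secondary alcohol proceeds with retention at C11 under conditions mild enough not to epimerise the α-acyloxy ketone.

Step 14
Reactants: 31
Product: 32 (5R,7E,10R,11S,13S,15RS)-11-acetoxy-15-hydroxy-8,9-secokaura-7,16-dien-9-one
Conditions: SeO2 (cat.), t-BuOOH, CH2Cl2, rt
Reagents that add atoms: tert-butyl hydroperoxide, CC(C)(C)OO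
Why: Riley allylic hydroxylation (ene reaction then [2,3]-shift) should select C15 because it is allylic to both C7=C8 (at its more substituted end, trans to C6) and C16=C17, and the new C15 centre is of no consequence since it is oxidised in the next step.

Step 15
Reactants: 32
Product: 33 (5R,7E,10R,11S,13S)-11-acetoxy-8,9-secokaura-7,16-diene-9,15-dione
Conditions: Dess–Martin periodinane, CH2Cl2, 0 °C
Reagents that add atoms: none
Why: Dess–Martin oxidation should convert the doubly allylic alcohol into the cross-conjugated dienone under near-neutral conditions that spare the α-acetoxy ketone.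

Step 16
Reactants: 33
Product: 35 (5R,7R,10R,11S,13R)-11-acetoxy-7-hydroxy-8,9-secokaura-8(14),16-diene-9,15-dione (the target), via C7 hydroperoxide 34 (not isolated)
Conditions: O2, hν (visible), tetraphenylporphyrin (cat.), CH2Cl2, 0 °C; then Me2S
Reagents that add atoms: oxygen, O=O
Why: The Schenck ene reaction of singlet oxygen with the s-cis enone C7=C8–C15=O follows the gem rule (oxygen to the β-carbon C7, hydrogen taken from C14, the group geminal to the carbonyl), moving the double bond to C8=C14; attack on the face opposite the ten-membered ring loop that leaves C13 through C12 should set 7R, and Me2S reduces the hydroperoxide.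

Compound list
1 | (+)-nopinone, (1R,5S)-6,6-dimethylbicyclo[3.1.1]heptan-2-one | O=C1CC[C@H]2C[C@@H]1C2(C)C | starting material
2 | acetaldehyde | CC=O | starting material
3 | lithium enolate of 1 (C2=C3; pinane centres unchanged; not isolated) | [Li+].[O-]C1=CC[C@H]2C[C@@H]1C2(C)C | intermediate
4 | lithium aldolate, lithium alkoxide of 3-(1-hydroxyethyl)nopinone (mixture at the two new centres; not isolated) | O=C1C(C(C)[O-])C[C@H]2C[C@@H]1C2(C)C.[Li+] | intermediate
5 | aldol mesylate, 3-[1-(methanesulfonyloxy)ethyl]nopinone (mixture at the two new centres; not isolated) | O=C1C(C(C)OS(C)(=O)=O)C[C@H]2C[C@@H]1C2(C)C | intermediate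
6 | (1R,5R)-3-[(E)-ethylidene]-6,6-dimethylbicyclo[3.1.1]heptan-2-one | O=C1/C(=C/C)C[C@H]2C[C@@H]1C2(C)C | intermediate
7 | (4R,6E)-6-ethylidene-4-(prop-1-en-2-yl)cyclohex-1-en-1-yl acetate (not isolated) | C/C=C1\C[C@H](C(C)=C)CC=C1OC(C)=O | intermediate
8 | (2E,4R)-2-ethylidene-4-(prop-1-en-2-yl)cyclohexan-1-one | O=C1/C(=C/C)C[C@@H](CC1)C(C)=C | intermediate
9 | (2E,4R)-4-(3-chloroprop-1-en-2-yl)-2-ethylidenecyclohexan-1-one | O=C1/C(=C/C)C[C@@H](CC1)C(=C)CCl | intermediate
10 | potassium (4R)-4-(3-chloroprop-1-en-2-yl)-2-ethenylcyclohex-1-en-1-olate (extended dienolate of 9; not isolated) | [K+].[O-]C1=C(C=C)C[C@@H](CC1)C(=C)CCl | intermediate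
11 | (1S,5R)-1-ethenyl-6-methylidenebicyclo[3.2.1]octan-2-one | O=C1CC[C@@H]2C[C@@]1(C=C)CC2=C | intermediate
12 | 2-methylpropanenitrile | CC(C)C#N | starting material
13 | 1-bromo-3-chloropropane | ClCCCBr | starting material
14 | 2-lithio-2-methylpropanenitrile (not isolated) | [Li]C(C)(C)C#N | intermediate
15 | 5-chloro-2,2-dimethylpentanenitrile | CC(C)(CCCCl)C#N | intermediate
16 | N-(diisobutylaluminio) aldimine of 17 (not isolated) | CC(C)C[Al](CC(C)C)N=CC(C)(C)CCCCl | intermediate
17 | 5-chloro-2,2-dimethylpentanal | CC(C)(CCCCl)C=O | intermediate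
18 | 1,1-dibromo-6-chloro-3,3-dimethylhex-1-ene | ClCCCC(C)(C)C=C(Br)Br | intermediate
19 | (6-chloro-3,3-dimethylhex-1-yn-1-yl)lithium (not isolated) | [Li]C#CC(C)(C)CCCCl | intermediate
20 | 7-chloro-4,4-dimethylhept-2-yne | CC#CC(C)(C)CCCCl | intermediate
21 | chloro[(2E)-7-chloro-4,4-dimethylhept-2-en-2-yl]zirconocene, methyl cis to C4 (Cp drawn σ-bonded; not isolated) | C/C(=C\C(C)(C)CCCCl)[Zr](Cl)(C1C=CC=C1)C1C=CC=C1 | intermediate
22 | (E)-7-chloro-2-iodo-4,4-dimethylhept-2-ene | C/C(I)=C\C(C)(C)CCCCl | intermediate
23 | [(2Z)-7-chloro-4,4-dimethylhept-2-en-2-yl]lithium, methyl cis to C4 (not isolated) | C/C([Li])=C\C(C)(C)CCCCl | intermediate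
24 | dichloro[(2E)-7-chloro-4,4-dimethylhept-2-en-2-yl]cerium, methyl cis to C4 (not isolated) | C/C(=C\C(C)(C)CCCCl)[Ce](Cl)Cl | intermediate
25 | (1S,2R,5R)-2-[(2E)-7-chloro-4,4-dimethylhept-2-en-2-yl]-1-ethenyl-6-methylidenebicyclo[3.2.1]octan-2-ol | O[C@@]1(/C(C)=C/C(C)(C)CCCCl)CC[C@@H]2C[C@@]1(C=C)CC2=C | intermediate
26 | potassium alkoxide of 25 (not isolated) | [K+].[O-][C@@]1(/C(C)=C/C(C)(C)CCCCl)CC[C@@H]2C[C@@]1(C=C)CC2=C | intermediate
27 | potassium (5R,7E,9Z,13R)-1-chloro-1,10:8,9-disecokaura-7,9,16-trien-9-olate: ten-membered ring closed, ring A still open (not isolated) | [K+].C=C1C/C2=C/C[C@H](C(C)(C)CCCCl)/C(C)=C(\[O-])CC[C@@H]1C2 | intermediate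
28 | (5R,7E,10R,13R)-8,9-secokaura-7,16-dien-9-one | C=C1C/C2=C/C[C@H]3[C@@](C)(CCCC3(C)C)C(=O)CC[C@@H]1C2 | intermediate
29 | potassium enolate of 28, C9(O−)=C11 with C12 cis to oxygen (not isolated) | [K+].C=C1C/C2=C/C[C@H]3[C@@](C)(CCCC3(C)C)/C([O-])=C/C[C@@H]1C2 | intermediate
30 | (5R,7E,10R,11S,13S)-11-hydroxy-8,9-secokaura-7,16-dien-9-one | C=C1C/C2=C/C[C@H]3[C@@](C)(CCCC3(C)C)C(=O)[C@@H](O)C[C@@H]1C2 | intermediate
31 | (5R,7E,10R,11S,13S)-11-acetoxy-8,9-secokaura-7,16-dien-9-one | C=C1C/C2=C/C[C@H]3[C@@](C)(CCCC3(C)C)C(=O)[C@@H](OC(C)=O)C[C@@H]1C2 | intermediate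
32 | (5R,7E,10R,11S,13S,15RS)-11-acetoxy-15-hydroxy-8,9-secokaura-7,16-dien-9-one | C=C1C(O)/C2=C/C[C@H]3[C@@](C)(CCCC3(C)C)C(=O)[C@@H](OC(C)=O)C[C@@H]1C2 | intermediate
33 | (5R,7E,10R,11S,13S)-11-acetoxy-8,9-secokaura-7,16-diene-9,15-dione | C=C1C(=O)/C2=C/C[C@H]3[C@@](C)(CCCC3(C)C)C(=O)[C@@H](OC(C)=O)C[C@@H]1C2 | intermediate
34 | (5R,7R,10R,11S,13R)-11-acetoxy-7-hydroperoxy-8,9-secokaura-8(14),16-diene-9,15-dione (not isolated) | C=C1C(=O)C2=C[C@H]1C[C@H](OC(C)=O)C(=O)[C@]1(C)CCCC(C)(C)[C@H]1C[C@H]2OO | intermediate
35 | (5R,7R,10R,11S,13R)-11-acetoxy-7-hydroxy-8,9-secokaura-8(14),16-diene-9,15-dione | C=C1C(=O)C2=C[C@H]1C[C@H](OC(C)=O)C(=O)[C@]1(C)CCCC(C)(C)[C@H]1C[C@H]2O | target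

Total step count: 16. Longest linear sequence: 12 steps (steps 5 to 16, from 12); the other branch (steps 1 to 4, then 10 to 16) has 11.

Steps most likely to fail

Step 11. The alkoxide may fragment or isomerise instead of rearranging, because C5 is a neopentyl-type terminus. The enolate may also be quenched by proton transfer, or lose HCl by elimination, before ring A closes. The fallback sets out from 25 and separates the two events under neutral conditions. Silylation with 1-(trimethylsilyl)imidazole should give the trimethylsilyl ether F1. Thermal siloxy-Cope rearrangement (sealed tube, toluene, about 200 °C) should give the ring-expanded silyl enol ether F2 through the same chair, so C5 is set as before. MeLi in THF then releases the regiodefined lithium enolate F3, which is cyclised in THF–DMPU and comes back to the route at 28.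

Step 12. The oxidant may attack the inner face of the enolate, or the enolate may react through another rotamer about C9–C10, and either would deliver the C11 epimer. The fallback sets out from 28 and turns face selection into an inversion. The hydroxylation is run as in step 12; if it returns the (11R)-hydroxy ketone F4, Mitsunobu esterification (PPh3, DIAD, AcOH, THF, 0 °C) should install the acetate with inversion and come back to the route at 31.

Step 16. The cross-conjugated dienone may react too slowly with singlet oxygen, so that photodegradation or an ene reaction at the exocyclic methylene takes over. The fallback sets out from 31 and runs the photooxygenation on the electron-rich C7=C8 double bond before C15 is oxidised. Hydrogen abstraction from the cyclopentane CH2 cis to C6 should give the hydroperoxide F5, which Me2S reduces to the allylic alcohol F6. Protection (Et3SiOTf, 2,6-lutidine) gives the triethylsilyl ether F7. Riley oxidation (SeO2, t-BuOOH) at the now doubly allylic C15 gives the alcohol F8, and Dess–Martin oxidation gives the silyl-protected dienone F9. HF·pyridine then removes the silyl group and arrives at 35.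

Further compounds
F1 | step 11 | trimethylsilyl ether of 25 | C[Si](C)(C)O[C@@]1(/C(C)=C/C(C)(C)CCCCl)CC[C@@H]2C[C@@]1(C=C)CC2=C
F2 | step 11 | (5R,7E,9Z,13R)-1-chloro-9-(trimethylsilyloxy)-1,10:8,9-disecokaura-7,9,16-triene | C=C1C/C2=C/C[C@H](C(C)(C)CCCCl)/C(C)=C(\O[Si](C)(C)C)CC[C@@H]1C2
F3 | step 11 | lithium (5R,7E,9Z,13R)-1-chloro-1,10:8,9-disecokaura-7,9,16-trien-9-olate | [Li+].C=C1C/C2=C/C[C@H](C(C)(C)CCCCl)/C(C)=C(\[O-])CC[C@@H]1C2
F4 | step 12 | (5R,7E,10R,11R,13S)-11-hydroxy-8,9-secokaura-7,16-dien-9-one | C=C1C/C2=C/C[C@H]3[C@@](C)(CCCC3(C)C)C(=O)[C@H](O)C[C@@H]1C2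
F5 | step 16 | (5R,7R,10R,11S,13R)-11-acetoxy-7-hydroperoxy-8,9-secokaura-8(14),16-dien-9-one | C=C1CC2=C[C@H]1C[C@H](OC(C)=O)C(=O)[C@]1(C)CCCC(C)(C)[C@H]1C[C@H]2OO
F6 | step 16 | (5R,7R,10R,11S,13R)-11-acetoxy-7-hydroxy-8,9-secokaura-8(14),16-dien-9-one | C=C1CC2=C[C@H]1C[C@H](OC(C)=O)C(=O)[C@]1(C)CCCC(C)(C)[C@H]1C[C@H]2O
F7 | step 16 | (5R,7R,10R,11S,13R)-11-acetoxy-7-(triethylsilyloxy)-8,9-secokaura-8(14),16-dien-9-one | C=C1CC2=C[C@H]1C[C@H](OC(C)=O)C(=O)[C@]1(C)CCCC(C)(C)[C@H]1C[C@H]2O[Si](CC)(CC)CC
F8 | step 16 | (5R,7R,10R,11S,13R,15RS)-11-acetoxy-15-hydroxy-7-(triethylsilyloxy)-8,9-secokaura-8(14),16-dien-9-one | C=C1C(O)C2=C[C@H]1C[C@H](OC(C)=O)C(=O)[C@]1(C)CCCC(C)(C)[C@H]1C[C@H]2O[Si](CC)(CC)CC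
F9 | step 16 | (5R,7R,10R,11S,13R)-11-acetoxy-7-(triethylsilyloxy)-8,9-secokaura-8(14),16-diene-9,15-dione | C=C1C(=O)C2=C[C@H]1C[C@H](OC(C)=O)C(=O)[C@]1(C)CCCC(C)(C)[C@H]1C[C@H]2O[Si](CC)(CC)CC
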